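**Plan**
- Retrosynthetic cuts: the C15 O–acetyl bond; then C1–C2 and C3–C4 together, which takes C2–C3 out of ring A as phenyl vinyl sulfone; then C9–C11 (side chain as a homoallylic borane); then C10–C1 and C10–CH3 (two enolate alkylations), back to (R)-carvone.
- Forward order: ring B is the carvone ring; C10 is made quaternary (CH3, then CH2I = C1); the enone becomes an enol triflate and the C11–C15 chain is joined at C9; the isopropenyl group becomes the C4–H ester; ring A is closed last in one pot.
- Enabling feature: C1 is an iodomethyl group on quaternary C10 (neopentyl, no β-hydrogen, so it can only be substituted) and C4–H is the one acidic C–H; both hang trans from the adjacent ring B atoms C10 and C5, so a two-carbon Michael acceptor (C2–C3) can bridge them into a trans-fused ring A.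
- Stereochemistry: C5 from (R)-carvone; C10 by alkylation anti to the isopropenyl group; C4 by attack of the acceptor on the enolate face turned away from C10; 13E from (E)-3-methylpent-2-en-4-yn-1-ol.

Key step: step 10

Remark: atom labels C1–C20 follow the labdane numbering of the target throughout; compounds 13–17 are carried as epimer mixtures at the future C4 and 21 as a mixture at C2, because both centres are erased later (enolisation in step 10, desulfonylation in step 11).

**Step 1**
Reactants: 1 (R)-(−)-carvone
Product: 3 (5R)-2,6-dimethyl-5-(prop-1-en-2-yl)cyclohex-2-en-1-one (6-methylcarvone; both C6 epimers), via lithium dienolate 2 (not isolated)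
Conditions: LiN(i-Pr)2, THF, −78 °C; MeI, −78 → 0 °C
Reagents that add atoms: iodomethane, CI
Why: Kinetic α′-deprotonation of the cross-conjugated enone and SN2 methylation of the dienolate (enolate alkylation) should give 6-methylcarvone; the new centre is left uncontrolled because it is re-enolised in step 2.

**Step 2**
Reactants: 3 6-methylcarvone
Product: 5 (5S,6S)-6-(iodomethyl)-2,6-dimethyl-5-(prop-1-en-2-yl)cyclohex-2-en-1-one (CH2I trans to isopropenyl), via lithium enolate 4 (not isolated)
Conditions: LiN(i-Pr)2, THF, −78 → 0 °C; CH2I2 (excess), DMPU, −78 °C → rt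
Reagents that add atoms: diiodomethane, ICI
Why: Enolate alkylation (iodomethylation): the tetrasubstituted enolate should attack CH2I2 at carbon on the face anti to the neighbouring isopropenyl group, so CH2I ends up trans and the methyl cis to it, which sets the quaternary centre that becomes C10.

**Step 3**
Reactants: 5 iodomethyl enone
Product: 7 (5S,6S)-6-(iodomethyl)-2,6-dimethyl-5-(prop-1-en-2-yl)cyclohex-1-en-1-yl trifluoromethanesulfonate, via lithium enolate 6 (not isolated)
Conditions: LiBH(s-Bu)3, THF, −78 °C; then PhNTf2, −78 °C → rt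
Reagents that add atoms: N-phenylbis(trifluoromethanesulfonimide), O=S(=O)(N(c1ccccc1)S(=O)(=O)C(F)(F)F)C(F)(F)F
Why: Conjugate reduction of the enone gives the C9–C8 enolate regiospecifically and O-sulfonylation traps it as the tetrasubstituted enol triflate (conjugate reduction–enolate triflation); the neopentyl iodide has no β-hydrogen and should resist hydride displacement at −78 °C.

**Step 4**
Reactants: 8 (E)-3-methylpent-2-en-4-yn-1-ol
Product: 9 (E)-tert-butyldimethyl[(3-methylpent-2-en-4-yn-1-yl)oxy]silane
Conditions: TBSCl, imidazole, DMF, 0 °C → rt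
Reagents that add atoms: tert-butyldimethylsilyl chloride, CC(C)(C)[Si](C)(C)Cl
Why: Standard silylation of a primary allylic alcohol; the alkene geometry is not touched.

**Step 5**
Reactants: 9 silyl enyne
Product: 10 (E)-tert-butyldimethyl[(3-methylpenta-2,4-dien-1-yl)oxy]silane
Conditions: H2 (1 atm, one equivalent taken up), Pd/CaCO3 poisoned with Pb(OAc)2 (Lindlar catalyst), quinoline, hexane, rt
Reagents that add atoms: none
Why: Lindlar semihydrogenation should stop the terminal alkyne at the vinyl group and leave the trisubstituted E-alkene unchanged.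

**Step 6**
Reactants: 10 silyl diene; 7 enol triflate
Product: 12 tert-butyl{[(2E)-5-[(5S,6S)-6-(iodomethyl)-2,6-dimethyl-5-(prop-1-en-2-yl)cyclohex-1-en-1-yl]-3-methylpent-2-en-1-yl]oxy}dimethylsilane, via homoallylic B-alkyl-9-BBN 11 (not isolated)
Conditions: 10 (1.6 equiv), 9-BBN (1.5 equiv), THF, 0 °C → rt; then 7, Pd(dppf)Cl2 (10 mol %), AsPh3, Cs2CO3, DMF/H2O, 50 °C
Reagents that add atoms: none
Why: 9-BBN should add to the monosubstituted terminus of the diene to give the primary homoallylic borane, which joins C11 to C9 by B-alkyl Suzuki–Miyaura coupling; the diene is kept in excess over 9-BBN so that no B–H is left for the isopropenyl group of 7, and the neopentyl C–I bond is not expected to add to zerovalent palladium.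

**Step 7**
Reactants: 12 coupled triene
Product: 14 primary alcohol in which the isopropenyl group on C5 has become CH(CH3)CH2OH (both epimers at the new centre; ring stereocentres unchanged), via alkylborane 13 (not isolated)
Conditions: 9-BBN, THF, 0 °C → rt; then NaOH, H2O2, 0 °C → rt
Reagents that add atoms: hydrogen peroxide, OO
Why: Hydroboration–oxidation: 9-BBN should add anti-Markovnikov to the 1,1-disubstituted alkene far faster than to the tri- and tetrasubstituted alkenes.

**Step 8**
Reactants: 14 primary alcohol
Product: 16 carboxylic acid (CH(CH3)CO2H on C5), via aldehyde 15 (not isolated)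
Conditions: TEMPO (cat.), PhI(OAc)2, MeCN/H2O, rt
Reagents that add atoms: water, O
Why: Oxoammonium-mediated oxidation (TEMPO/PhI(OAc)2) should take the primary alcohol through the aldehyde hydrate to the acid without touching alkenes, silyl ether or alkyl iodide.

**Step 9**
Reactants: 16 carboxylic acid
Product: 17 2-(trimethylsilyl)ethyl ester of 16
Conditions: Me3SiCH2CH2OH, DCC, DMAP (cat.), CH2Cl2, 0 °C → rt
Reagents that add atoms: 2-(trimethylsilyl)ethanol, C[Si](C)(C)CCO
Why: Steglich esterification installs an ester that survives enolate chemistry and can later be removed by fluoride without attack at the hindered carbonyl.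

**Step 10**
Reactants: 17 iodo ester; 18 phenyl vinyl sulfone
Product: 21 2-(trimethylsilyl)ethyl (4S,5R,10S)-15-(tert-butyldimethylsilyloxy)-2-(phenylsulfonyl)labda-8,13E-dien-19-oate (both C2 epimers), via lithium ester enolate 19 (not isolated), via lithium sulfonyl carbanion 20 (not isolated)
Conditions: LiN(i-Pr)2 (1.05 equiv), THF, −78 °C; 18 (1.0 equiv, added slowly), −78 → −30 °C; then DMPU, rt → 50 °C
Reagents that add atoms: none
Why: LiN(i-Pr)2 removes the only acidic C–H (C4–H) to give the tetrasubstituted ester enolate 19, which adds in conjugate fashion to phenyl vinyl sulfone (C3–C4 bond) to give the α-sulfonyl carbanion 20; on warming with DMPU this carbanion displaces iodide from the neopentyl C1 (C1–C2 bond). The closest known reaction type is the Michael-initiated ring closure (conjugate addition to a vinyl sulfone followed by intramolecular alkylation of the sulfonyl carbanion by a tethered halide), an anionic [4+2] annulation. Ring A closes in the 6-exo-tet mode through a chair transition state, and the trans ring fusion is already built into the substrate, because C1 and C4 stand trans on C10 and C5 of ring B, both equatorial in the favoured half-chair. The new stereocentre C4 is controlled by C5: with C5–H eclipsing the enolate double bond (allylic 1,3-strain) the quaternary C10 shields one face, so the acceptor should enter anti to C10, which places the ester β (axial, cis to the C10 methyl) and the methyl α; C2 need not be controlled because the sulfonyl group is removed in step 11. The step needs conjugate addition to outrun any direct reaction of the enolate with the iodide, and substitution without elimination: the iodide has no β-hydrogen and direct attack by the enolate (4-exo-tet at C4, or at oxygen) is slow at −78 °C, so only the tethered sulfonyl carbanion, held at high effective molarity, should alkylate it.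

**Step 11**
Reactants: 21 sulfonyl decalin ester
Product: 22 2-(trimethylsilyl)ethyl (4S,5R,10S)-15-(tert-butyldimethylsilyloxy)labda-8,13E-dien-19-oate
Conditions: Mg, MeOH/THF, rt → 50 °C
Reagents that add atoms: none
Why: Reductive desulfonylation by electron transfer from magnesium in methanol should cleave the C2–S bond of both epimers and leave the hindered ester, the silyl ether and the unconjugated alkenes untouched.

**Step 12**
Reactants: 22 silyl ester
Product: 23 (4S,5R,10S)-15-hydroxylabda-8,13E-dien-19-oic acid
Conditions: Bu4NF (excess), THF, rt; work-up with dilute HCl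
Reagents that add atoms: none
Why: Fluoride desilylation: attack at silicon fragments the 2-(trimethylsilyl)ethyl ester to the carboxylate, ethene and Me3SiF without any attack at the hindered axial carbonyl, and the allylic silyl ether is cleaved in the same pot.

**Step 13**
Reactants: 23 hydroxy acid
Product: 24 (4S,5R,10S)-15-acetoxylabda-8,13E-dien-19-oic acid (target)
Conditions: Ac2O, pyridine, DMAP (cat.), CH2Cl2, 0 °C → rt; aqueous work-up
Reagents that add atoms: acetic anhydride, CC(=O)OC(C)=O
Why: Acyl transfer to the primary allylic alcohol; the tertiary axial carboxylic acid should not be acylated, and any mixed anhydride is hydrolysed on aqueous work-up.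

**Compound list**
1 | (R)-(−)-carvone | CC1=CC[C@@H](C(C)=C)CC1=O | starting material
2 | lithium dienolate of carvone (C6-deprotonated) | CC1=CC[C@@H](C(C)=C)C=C1O[Li] | intermediate
3 | (5R)-2,6-dimethyl-5-(prop-1-en-2-yl)cyclohex-2-en-1-one, C6 epimers | CC1=CC[C@@H](C(C)=C)C(C)C1=O | intermediate
4 | lithium enolate of 3 | CC1=CC[C@@H](C(C)=C)C(C)=C1O[Li] | intermediate
5 | (5S,6S)-6-(iodomethyl)-2,6-dimethyl-5-(prop-1-en-2-yl)cyclohex-2-en-1-one | CC1=CC[C@@H](C(C)=C)[C@](C)(CI)C1=O | intermediate
6 | lithium enolate from conjugate reduction of 5 | [Li]OC1=C(C)CC[C@@H](C(C)=C)[C@]1(C)CI | intermediate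
7 | (5S,6S)-6-(iodomethyl)-2,6-dimethyl-5-(prop-1-en-2-yl)cyclohex-1-en-1-yl trifluoromethanesulfonate | O=S(=O)(OC1=C(C)CC[C@@H](C(C)=C)[C@]1(C)CI)C(F)(F)F | intermediate
8 | (E)-3-methylpent-2-en-4-yn-1-ol | C#C/C(C)=C/CO | starting material
9 | (E)-tert-butyldimethyl[(3-methylpent-2-en-4-yn-1-yl)oxy]silane | C#C/C(C)=C/CO[Si](C)(C)C(C)(C)C | intermediate
10 | (E)-tert-butyldimethyl[(3-methylpenta-2,4-dien-1-yl)oxy]silane | C=C/C(C)=C/CO[Si](C)(C)C(C)(C)C | intermediate
11 | 9-[(E)-5-(tert-butyldimethylsilyloxy)-3-methylpent-3-en-1-yl]-9-borabicyclo[3.3.1]nonane | CC(C)(C)[Si](C)(C)OC/C=C(\C)CCB1C2CCCC1CCC2 | intermediate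
12 | tert-butyl{[(2E)-5-[(5S,6S)-6-(iodomethyl)-2,6-dimethyl-5-(prop-1-en-2-yl)cyclohex-1-en-1-yl]-3-methylpent-2-en-1-yl]oxy}dimethylsilane | CC(C)(C)[Si](C)(C)OC/C=C(\C)CCC1=C(C)CC[C@@H](C(C)=C)[C@]1(C)CI | intermediate
13 | alkylborane from 12 (9-BBN on the terminal carbon of the former isopropenyl group) | CC(C)(C)[Si](C)(C)OC/C=C(\C)CCC1=C(C)CC[C@@H](C(C)CB2C3CCCC2CCC3)[C@]1(C)CI | intermediate
14 | primary alcohol (1-hydroxypropan-2-yl on C5; epimers at the new centre) | CC(C)(C)[Si](C)(C)OC/C=C(\C)CCC1=C(C)CC[C@@H](C(C)CO)[C@]1(C)CI | intermediate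
15 | aldehyde (1-oxopropan-2-yl on C5) | CC(C)(C)[Si](C)(C)OC/C=C(\C)CCC1=C(C)CC[C@@H](C(C)C=O)[C@]1(C)CI | intermediate
16 | carboxylic acid (1-carboxyethyl on C5) | CC(C)(C)[Si](C)(C)OC/C=C(\C)CCC1=C(C)CC[C@@H](C(C)C(=O)O)[C@]1(C)CI | intermediate
17 | 2-(trimethylsilyl)ethyl ester of 16 | CC(C)(C)[Si](C)(C)OC/C=C(\C)CCC1=C(C)CC[C@@H](C(C)C(=O)OCC[Si](C)(C)C)[C@]1(C)CI | intermediate
18 | phenyl vinyl sulfone | C=CS(=O)(=O)c1ccccc1 | starting material
19 | lithium ester enolate of 17 (C4 planar) | CC(C)(C)[Si](C)(C)OC/C=C(\C)CCC1=C(C)CC[C@@H](C(C)=C(O[Li])OCC[Si](C)(C)C)[C@]1(C)CI | intermediate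
20 | lithium α-sulfonyl carbanion (C3–C4 bond formed, lithium on C2) | CC(C)(C)[Si](C)(C)OC/C=C(\C)CCC1=C(C)CC[C@@H]([C@](C)(CC([Li])S(=O)(=O)c2ccccc2)C(=O)OCC[Si](C)(C)C)[C@]1(C)CI | intermediate
21 | 2-(trimethylsilyl)ethyl (4S,5R,10S)-15-(tert-butyldimethylsilyloxy)-2-(phenylsulfonyl)labda-8,13E-dien-19-oate, C2 epimers | CC(C)(C)[Si](C)(C)OC/C=C(\C)CCC1=C(C)CC[C@H]2[C@@](C)(C(=O)OCC[Si](C)(C)C)CC(S(=O)(=O)c3ccccc3)C[C@]12C | intermediate
22 | 2-(trimethylsilyl)ethyl (4S,5R,10S)-15-(tert-butyldimethylsilyloxy)labda-8,13E-dien-19-oate | CC(C)(C)[Si](C)(C)OC/C=C(\C)CCC1=C(C)CC[C@H]2[C@@](C)(C(=O)OCC[Si](C)(C)C)CCC[C@]12C | intermediate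
23 | (4S,5R,10S)-15-hydroxylabda-8,13E-dien-19-oic acid | OC/C=C(\C)CCC1=C(C)CC[C@H]2[C@@](C)(C(=O)O)CCC[C@]12C | intermediate
24 | (4S,5R,10S)-15-acetoxylabda-8,13E-dien-19-oic acid (CNP0326733.1) | CC(=O)OC/C=C(\C)CCC1=C(C)CC[C@H]2[C@@](C)(C(=O)O)CCC[C@]12C | target

**Step count**
Total steps: 13. Longest linear sequence: 11 steps (steps 1–3 and 6–13, from (R)-carvone).

**Steps most likely to fail**

Step 10. The ring-closing displacement at the neopentyl carbon may be too slow, so that the open-chain conjugate adduct is merely protonated on work-up, or the acceptor may approach both faces of the enolate. The fallback sets out from 17 and comes back at 22; it makes the two bonds in separate known operations and avoids any SN2 reaction at C1. Alkylation of the enolate of 17 (LiN(i-Pr)2, then methyl bromoacetate) should give the diester F1, with the C3–C4 bond in place. SmI2 in THF with catalytic Fe(dbm)3 should then turn the iodide into an organosamarium that attacks the methyl ester in an intramolecular Barbier-type acyl substitution, giving the ring A ketone F2 (carbonyl at C2). Condensation with tosylhydrazine gives the tosylhydrazone F3, and its reduction with catecholborane and NaOAc should deliver 22.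

Step 6. Transmetalation at the crowded alkenylpalladium (tetrasubstituted triflate next to the quaternary carbon) may be slow, so that the triflate is hydrolysed or reduced and the borane is lost by β-hydride elimination. The fallback sets out from 10 and 7 and comes back at 12; it replaces the borane by an organozinc nucleophile. Hydroboration of 10 with 9-BBN as in step 6, then iodinolysis (I2, NaOMe), should give the homoallylic iodide F4. Zinc insertion (Zn dust, LiCl, THF) gives the alkylzinc iodide F5, which is joined to 7 by Negishi coupling (Pd2(dba)3, SPhos, THF/NMP, rt → 50 °C).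

Step 2. The hindered tetrasubstituted enolate may react sluggishly with CH2I2, with proton transfer or O-alkylation taking over. The fallback sets out from 3 and comes back at 5; it splits the step into an aldol reaction and a substitution at oxygen-activated carbon. The enolate of 3 (LiN(i-Pr)2) is treated with monomeric formaldehyde (from cracked paraformaldehyde) to give the hydroxymethyl ketone F6, again anti to the isopropenyl group. Appel iodination (PPh3, I2, imidazole, toluene, 80 °C) then gives 5.

**Further compounds**
F1 | step 10 | diester: 17 carrying a methoxycarbonylmethyl group on C4 (C4 configured as in the target) | CC(C)(C)[Si](C)(C)OC/C=C(\C)CCC1=C(C)CC[C@@H]([C@](C)(CC(=O)OC)C(=O)OCC[Si](C)(C)C)[C@]1(C)CI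
F2 | step 10 | 2-(trimethylsilyl)ethyl (4S,5R,10S)-15-(tert-butyldimethylsilyloxy)-2-oxolabda-8,13E-dien-19-oate | CC(C)(C)[Si](C)(C)OC/C=C(\C)CCC1=C(C)CC[C@H]2[C@@](C)(C(=O)OCC[Si](C)(C)C)CC(=O)C[C@]12C
F3 | step 10 | tosylhydrazone of F2 | CC(C)(C)[Si](C)(C)OC/C=C(\C)CCC1=C(C)CC[C@H]2[C@@](C)(C(=O)OCC[Si](C)(C)C)CC(=NNS(=O)(=O)c3ccc(C)cc3)C[C@]12C
F4 | step 6 | (E)-tert-butyl[(5-iodo-3-methylpent-2-en-1-yl)oxy]dimethylsilane | CC(C)(C)[Si](C)(C)OC/C=C(\C)CCI
F5 | step 6 | (E)-[5-(tert-butyldimethylsilyloxy)-3-methylpent-3-en-1-yl]zinc iodide | CC(C)(C)[Si](C)(C)OC/C=C(\C)CC[Zn]I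
F6 | step 2 | (5S,6R)-6-(hydroxymethyl)-2,6-dimethyl-5-(prop-1-en-2-yl)cyclohex-2-en-1-one | CC1=CC[C@@H](C(C)=C)[C@](C)(CO)C1=O
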